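## Retrosynthetic overview

1. Ring numbering used below: C1 = C(CH3)(CH2CH2CO2H), C2 = CH(CH2OAr), C3 = C(CH3)=, C4 = =CH, C5 = CH(isopropenyl), C6 = CH2. Enabling feature: the OCH2 carbon on C2 and the isopropenyl sp2 carbon on C5 are cis and 1,4 across C3=C4, so they can be joined as a temporary two-carbon bridge (the cyclohexene becomes one ring of a bicyclo[2.2.2]octadiene); the C1 propanoic arm is cis to that bridge, so its terminal oxygen can be strapped to the bridge's enol oxygen.
2. Target ⇐ alcohol oxidation, desilylation and Mitsunobu etherification with umbelliferone ⇐ cyclohexenylmethanol 23 ⇐ reductive Grob fragmentation of a bicyclo[2.2.2]octenone, which cuts the bridge bond and releases CH2OH on C2 and isopropenyl on C5, cis by construction.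
3. Bicycle ⇐ Diels–Alder reaction of the silylene-strapped 2-silyloxycyclohexa-1,3-diene 12 with p-tolyl 1-propynyl sulfone 15, forming C4–C5 and C2–C3 (sulfonyl carbon becomes C4, methyl carbon becomes C3).
4. 12 ⇐ (R)-5-(3-hydroxypropyl)-2,5-dimethylcyclohex-2-enone 9 ⇐ copper-catalysed asymmetric conjugate addition to 3-methylcyclohex-2-enone (sets C1), then α-methylation and dehydrogenation.
5. Ring order: the cyclohexenone ring of the starting material first; the cyclohexene ring of the target second (Diels–Alder); the first ring is then cut open, its carbonyl carbon becoming the OCH2 and its α-carbon the isopropenyl carbon.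

Key step: step 7

Assumption: carbons that later become sp2 (C2 of 7; the hydroxymethyl-bearing carbon of 19–21; the carbinol carbon of 21) are carried as epimer mixtures, and sulfone 15 is prepared rather than bought.

## Route

Step 1
Reactants: 1 3-methylcyclohex-2-en-1-one; 2 (3-bromopropoxy)(tert-butyl)dimethylsilane
Product: 5 (S)-3-{3-[(tert-butyldimethylsilyl)oxy]propyl}-3-methylcyclohexan-1-one, via Grignard reagent 3 (not isolated), via bromomagnesium enolate 4 (not isolated)
Conditions: Mg, Et2O (2 → 3); Cu(OTf)2 (3 mol%), chiral imidazolinium salt (NHC precursor, 4 mol%, the enantiomer that gives the S ketone), Et2O, 0 °C, slow addition of 1; aq. NH4Cl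
Reagents that add atoms: none
Why: Copper–NHC-catalysed asymmetric conjugate addition of a primary alkyl Grignard reagent to 3-methylcyclohex-2-enone is an established way to β-quaternary cyclohexanones, and the chiral ligand sets the quaternary stereocentre (future C1) by enantiofacial selection at the β-carbon.

Step 2
Reactants: 5 (S)-3-{3-[(tert-butyldimethylsilyl)oxy]propyl}-3-methylcyclohexan-1-one
Product: 7 (5S)-5-{3-[(tert-butyldimethylsilyl)oxy]propyl}-2,5-dimethylcyclohexan-1-one (C2 epimer mixture), via lithium enolate 6 (not isolated)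
Conditions: LDA (1.1 equiv), THF, −78 °C; MeI, −78 → 0 °C
Reagents that add atoms: iodomethane, CI
Why: Kinetic enolisation with LDA should occur at the unhindered C6 methylene and not at the neopentyl methylene next to the quaternary carbon, and enolate alkylation then installs the methyl that ends as the isopropenyl methyl (the new stereocentre is erased in step 3).

Step 3
Reactants: 7 (5S)-5-{3-[(tert-butyldimethylsilyl)oxy]propyl}-2,5-dimethylcyclohexan-1-one
Product: 8 (R)-5-{3-[(tert-butyldimethylsilyl)oxy]propyl}-2,5-dimethylcyclohex-2-en-1-one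
Conditions: IBX (2 equiv), DMSO/PhF, 70 °C
Reagents that add atoms: none
Why: IBX-mediated α,β-dehydrogenation of ketones can only introduce the C2=C3 double bond here, because the other α-carbon adjoins the quaternary centre, which also blocks over-oxidation to a dienone or phenol.

Step 4
Reactants: 8 (R)-5-{3-[(tert-butyldimethylsilyl)oxy]propyl}-2,5-dimethylcyclohex-2-en-1-one
Product: 9 (R)-5-(3-hydroxypropyl)-2,5-dimethylcyclohex-2-en-1-one
Conditions: p-TsOH·H2O (5 mol%), MeOH, rt
Reagents that add atoms: none
Why: Acid-catalysed methanolysis of the primary TBS ether frees the alcohol that anchors the strap, the enone and the quaternary centre being inert under these conditions.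

Step 5
Reactants: 9 (R)-5-(3-hydroxypropyl)-2,5-dimethylcyclohex-2-en-1-one
Product: 12 (8R)-8,11-dimethyl-3,3-di(propan-2-yl)-2,4-dioxa-3-silabicyclo[6.3.1]dodeca-1(12),10-diene (strapped diene), via chlorosilyl ether 10 (not isolated), via lithium dienolate 11 (not isolated)
Conditions: i-Pr2SiCl2 (3 equiv), imidazole (1.2 equiv), CH2Cl2, 0 °C; pentane, filtration under Ar, excess silane removed in vacuo; LDA (1.1 equiv), THF (2 mM), −78 → 0 °C
Reagents that add atoms: dichlorodi(propan-2-yl)silane, CC(C)[Si](Cl)(Cl)C(C)C
Why: Proposed new method: closure of a nine-membered 1,3-dioxa-2-silacycle by intramolecular O-silylation of a kinetic cross-conjugated lithium dienolate with a tethered alkoxy(chloro)silane; LDA should remove the α′-proton (the CH2 next to the quaternary carbon, as in the kinetic enolisation of isophorone) irreversibly at −78 °C faster than it attacks the hindered Si–Cl bond, the hard enolate oxygen should then displace chloride from the silicon held nearby, high dilution favouring ring closure over oligomerisation, and the (E)-enol ether that the ring must contain is tolerable in a nine-membered ring with two long Si–O bonds; the closest known reaction types are the stepwise synthesis of unsymmetrical diisopropylsilyl bis(enol) ethers and silaketal tethers from i-Pr2SiCl2 and the O-silylation of kinetic cyclohexenone dienolates to 2-silyloxy-1,3-dienes; no stereocentre is formed.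

Step 6
Reactants: 13 trimethyl(prop-1-yn-1-yl)silane; 14 4-methylbenzenesulfonyl chloride
Product: 15 1-methyl-4-(prop-1-yn-1-ylsulfonyl)benzene
Conditions: AlCl3 (1.1 equiv), CH2Cl2, 0 °C → rt
Reagents that add atoms: none
Why: Aluminium chloride-promoted ipso-sulfonylation of a silylalkyne with an arenesulfonyl chloride (Friedel–Crafts-type desilylative substitution) is the standard preparation of acetylenic sulfones.

Step 7
Reactants: 12 strapped diene; 15 1-methyl-4-(prop-1-yn-1-ylsulfonyl)benzene
Product: 16 strapped Diels–Alder adduct (2,5,7-trimethyl-3-tosylbicyclo[2.2.2]octa-2,5-diene core; C1 is the bridgehead bonded to C2/C6/C7; C6–O and the C7 propyl arm are joined through O–Si(i-Pr)2–O; C7 methyl syn to the C2=C3 bridge)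
Conditions: 15 (1.5 equiv), PhMe, BHT (cat.), 85 °C, sealed tube
Reagents that add atoms: none
Why: The mechanism is a concerted, asynchronous normal-demand [4+2] cycloaddition in which the diene HOMO, largest at the enol-ether terminus, meets the LUMO of the acetylenic sulfone, largest at the methyl-bearing β-carbon, so the bond next to the quaternary carbon (C2–C3) forms in the lead. The closest known reaction type is the Diels–Alder reaction of 2-silyloxycyclohexa-1,3-dienes with acetylenic sulfones and esters (and the related double Michael reaction of cross-conjugated dienolates) to bicyclo[2.2.2]octadienes. The new six-membered ring, which is the cyclohexene of the target (C5–C4=C3–C2 joined to the existing C1–C6 unit), closes by suprafacial [π4s+π2s] union of diene and alkyne and completes the bicyclo[2.2.2]octa-2,5-diene in the same event. The two bridgeheads (future C5 and C2) are formed on one face of the diene and are therefore cis, and their configuration relative to the quaternary carbon is fixed by the strap, which crosses the face of the (E)-enol-ether double bond on the side of the propyl arm and locks that arm pseudoaxial, so the alkyne must add anti to the arm and syn to the methyl group. The step needs regioselectivity (secured by the para relation of silyloxy donor and sulfonyl acceptor), facial selectivity (secured by the strap) and freedom from Alder–Rickert retro-cleavage (secured by the activated dienophile, which allows reaction below 100 °C).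

Step 8
Reactants: 16 strapped Diels–Alder adduct
Product: 17 desulfonylated strapped bicyclo[2.2.2]octa-2,5-diene (C3–H in place of C3–Ts)
Conditions: Na(Hg) (5%), Na2HPO4, THF/MeOH, −20 °C
Reagents that add atoms: none
Why: Buffered sodium amalgam cleaves the C(sp2)–S bond of the vinyl sulfone by two-electron reduction and protonation (reductive desulfonylation, as used for cycloadducts of sulfonyl acetylenes), the ring fixing the double-bond position and the buffer sparing the silyl enol ether.

Step 9
Reactants: 17 desulfonylated strapped bicyclo[2.2.2]octa-2,5-diene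
Product: 19 6-(hydroxymethyl)-3,6,8-trimethyl-8-[3-({methyl[di(propan-2-yl)]silyl}oxy)propyl]bicyclo[2.2.2]oct-2-en-5-one (ketone carbon bonded to the bridgehead next to the quaternary C8; epimers at C6), via lithium enolate 18 (not isolated)
Conditions: MeLi (1.05 equiv), THF, 0 °C; then HCHO (g, from cracked paraformaldehyde), −78 °C; H2O
Reagents that add atoms: methyllithium, [Li]C; formaldehyde, C=O
Why: Methyllithium attacks silicon of the silyl enol ether and expels the better leaving group, the regiodefined bicyclic lithium enolate (enolisation toward the bridgehead is forbidden), which caps the arm oxygen as a robust methyldiisopropylsilyl ether, and the enolate is then hydroxymethylated by aldol addition to monomeric formaldehyde; the new quaternary stereocentre is irrelevant because this carbon becomes sp2 in step 11.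

Step 10
Reactants: 19 β-hydroxy ketone
Product: 20 6-[(methanesulfonyloxy)methyl]-3,6,8-trimethyl-8-[3-({methyl[di(propan-2-yl)]silyl}oxy)propyl]bicyclo[2.2.2]oct-2-en-5-one (β-mesyloxy ketone; epimers at C6)
Conditions: MsCl, Et3N, CH2Cl2, 0 °C
Reagents that add atoms: methanesulfonyl chloride, CS(Cl)(=O)=O
Why: Sulfonylation of the primary alcohol with mesyl chloride and triethylamine gives a β-mesyloxy ketone that cannot undergo E1cB elimination because its α-carbon is quaternary.

Step 11
Reactants: 20 β-mesyloxy ketone
Product: 23 {(1R,4S,6R)-2,6-dimethyl-6-[3-({methyl[di(propan-2-yl)]silyl}oxy)propyl]-4-(prop-1-en-2-yl)cyclohex-2-en-1-yl}methanol, via mesyloxy alkoxide 21 (not isolated), via aldehyde 22 (not isolated)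
Conditions: LiAlH4 (3 equiv), THF, −20 °C → rt; Rochelle salt work-up
Reagents that add atoms: none
Why: Hydride reduction of the ketone gives a 1,3-alkoxy mesylate that should undergo Grob (Wharton-type) fragmentation, the alkoxide expelling the ring C–C bond antiperiplanar to the freely rotating CH2–OMs bond to unveil the isopropenyl group and an aldehyde that the excess hydride reduces at once, so the two bridgehead stereocentres pass unchanged and cis into the cyclohexene.

Step 12
Reactants: 23 cyclohexenylmethanol; 24 7-hydroxy-2H-chromen-2-one (umbelliferone)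
Product: 25 7-{[(1R,4S,6R)-2,6-dimethyl-6-[3-({methyl[di(propan-2-yl)]silyl}oxy)propyl]-4-(prop-1-en-2-yl)cyclohex-2-en-1-yl]methoxy}-2H-chromen-2-one
Conditions: PPh3, DIAD, THF, 0 °C → rt
Reagents that add atoms: none
Why: Mitsunobu etherification of the primary alcohol with the acidic phenol umbelliferone forms the aryl ether at a CH2 carbon, so no stereocentre is involved.

Step 13
Reactants: 25 silyl-protected aryl ether
Product: 26 7-{[(1R,4S,6R)-6-(3-hydroxypropyl)-2,6-dimethyl-4-(prop-1-en-2-yl)cyclohex-2-en-1-yl]methoxy}-2H-chromen-2-one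
Conditions: TBAF, THF, 0 °C → rt
Reagents that add atoms: none
Why: Fluoride-mediated cleavage of the trialkylsilyl ether frees the primary alcohol without touching the coumarin lactone, the aryl ether or the alkenes.

Step 14
Reactants: 26 primary alcohol
Product: 27 3-[(1R,2R,5S)-1,3-dimethyl-2-{[(2-oxo-2H-chromen-7-yl)oxy]methyl}-5-(prop-1-en-2-yl)cyclohex-3-en-1-yl]propanoic acid (target)
Conditions: TEMPO (20 mol%), PhI(OAc)2 (2.5 equiv), MeCN/H2O (1:1), rt
Reagents that add atoms: water, O
Why: TEMPO/PhI(OAc)2 oxidation in aqueous acetonitrile takes the primary alcohol through the aldehyde hydrate to the carboxylic acid under near-neutral conditions that should spare the isopropenyl group, the ring alkene and the coumarin.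

## Compound list

1 | 3-methylcyclohex-2-en-1-one | CC1=CC(=O)CCC1 | starting material
2 | (3-bromopropoxy)(tert-butyl)dimethylsilane | BrCCCO[Si](C)(C)C(C)(C)C | starting material
3 | {3-[(tert-butyldimethylsilyl)oxy]propyl}magnesium bromide | Br[Mg]CCCO[Si](C)(C)C(C)(C)C | intermediate (not isolated)
4 | bromomagnesium (S)-3-{3-[(tert-butyldimethylsilyl)oxy]propyl}-3-methylcyclohex-1-en-1-olate | Br[Mg]OC1=C[C@](C)(CCCO[Si](C)(C)C(C)(C)C)CCC1 | intermediate (not isolated)
5 | (S)-3-{3-[(tert-butyldimethylsilyl)oxy]propyl}-3-methylcyclohexan-1-one | O=C1C[C@](C)(CCCO[Si](C)(C)C(C)(C)C)CCC1 | intermediate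
6 | lithium (S)-5-{3-[(tert-butyldimethylsilyl)oxy]propyl}-5-methylcyclohex-1-en-1-olate | [Li]OC1=CCC[C@@](C)(CCCO[Si](C)(C)C(C)(C)C)C1 | intermediate (not isolated)
7 | (5S)-5-{3-[(tert-butyldimethylsilyl)oxy]propyl}-2,5-dimethylcyclohexan-1-one (C2 epimers) | CC1CC[C@@](C)(CCCO[Si](C)(C)C(C)(C)C)CC1=O | intermediate
8 | (R)-5-{3-[(tert-butyldimethylsilyl)oxy]propyl}-2,5-dimethylcyclohex-2-en-1-one | CC1=CC[C@@](C)(CCCO[Si](C)(C)C(C)(C)C)CC1=O | intermediate
9 | (R)-5-(3-hydroxypropyl)-2,5-dimethylcyclohex-2-en-1-one | CC1=CC[C@@](C)(CCCO)CC1=O | intermediate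
10 | (R)-5-(3-{[chlorodi(propan-2-yl)silyl]oxy}propyl)-2,5-dimethylcyclohex-2-en-1-one | CC1=CC[C@@](C)(CCCO[Si](Cl)(C(C)C)C(C)C)CC1=O | intermediate (not isolated)
11 | lithium (R)-6-(3-{[chlorodi(propan-2-yl)silyl]oxy}propyl)-3,6-dimethylcyclohexa-1,3-dien-2-olate | CC1=CC[C@@](C)(CCCO[Si](Cl)(C(C)C)C(C)C)C=C1O[Li] | intermediate (not isolated)
12 | (8R)-8,11-dimethyl-3,3-di(propan-2-yl)-2,4-dioxa-3-silabicyclo[6.3.1]dodeca-1(12),10-diene | CC1=CC[C@]2(C)C=C1O[Si](C(C)C)(C(C)C)OCCC2 | intermediate
13 | trimethyl(prop-1-yn-1-yl)silane | CC#C[Si](C)(C)C | starting material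
14 | 4-methylbenzenesulfonyl chloride | Cc1ccc(S(Cl)(=O)=O)cc1 | starting material
15 | 1-methyl-4-(prop-1-yn-1-ylsulfonyl)benzene | CC#CS(=O)(=O)c1ccc(C)cc1 | intermediate
16 | strapped adduct: 2,5,7-trimethyl-3-tosylbicyclo[2.2.2]octa-2,5-diene, C6–O and C7–(CH2)3–O bridged by Si(i-Pr)2, C7 methyl syn to C2=C3 | CC=2[C@@H]1C(S(=O)(=O)c3ccc(C)cc3)=C(C)[C@H](C=2O[Si]4(C(C)C)C(C)C)[C@](C)(CCCO4)C1 | intermediate
17 | desulfonylated strapped adduct (C3–H) | CC=2[C@@H]1C=C(C)[C@H](C=2O[Si]4(C(C)C)C(C)C)[C@](C)(CCCO4)C1 | intermediate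
18 | lithium enolate of the bicyclic ketone, arm as O–Si(i-Pr)2Me ether | CC=2[C@@H]1C=C(C)[C@H](C=2O[Li])[C@](C)(CCCO[Si](C)(C(C)C)C(C)C)C1 | intermediate (not isolated)
19 | 6-(hydroxymethyl)-3,6,8-trimethyl-8-[3-({methyl[di(propan-2-yl)]silyl}oxy)propyl]bicyclo[2.2.2]oct-2-en-5-one (C6 epimers) | CC2(CO)[C@@H]1C=C(C)[C@H](C2=O)[C@](C)(CCCO[Si](C)(C(C)C)C(C)C)C1 | intermediate
20 | 6-[(methanesulfonyloxy)methyl]-3,6,8-trimethyl-8-[3-({methyl[di(propan-2-yl)]silyl}oxy)propyl]bicyclo[2.2.2]oct-2-en-5-one (C6 epimers) | CC2(COS(C)(=O)=O)[C@@H]1C=C(C)[C@H](C2=O)[C@](C)(CCCO[Si](C)(C(C)C)C(C)C)C1 | intermediate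
21 | lithium alkoxide from hydride addition to the ketone of 20 (carbinol epimers) | CC2(COS(C)(=O)=O)[C@@H]1C=C(C)[C@H](C2O[Li])[C@](C)(CCCO[Si](C)(C(C)C)C(C)C)C1 | intermediate (not isolated)
22 | (1R,4S,6R)-2,6-dimethyl-6-[3-({methyl[di(propan-2-yl)]silyl}oxy)propyl]-4-(prop-1-en-2-yl)cyclohex-2-ene-1-carbaldehyde | C=C(C)[C@@H]1C=C(C)[C@H](C=O)[C@](C)(CCCO[Si](C)(C(C)C)C(C)C)C1 | intermediate (not isolated)
23 | {(1R,4S,6R)-2,6-dimethyl-6-[3-({methyl[di(propan-2-yl)]silyl}oxy)propyl]-4-(prop-1-en-2-yl)cyclohex-2-en-1-yl}methanol | C=C(C)[C@@H]1C=C(C)[C@H](CO)[C@](C)(CCCO[Si](C)(C(C)C)C(C)C)C1 | intermediate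
24 | 7-hydroxy-2H-chromen-2-one (umbelliferone) | Oc1ccc2ccc(=O)oc2c1 | starting material
25 | 7-{[(1R,4S,6R)-2,6-dimethyl-6-[3-({methyl[di(propan-2-yl)]silyl}oxy)propyl]-4-(prop-1-en-2-yl)cyclohex-2-en-1-yl]methoxy}-2H-chromen-2-one | C=C(C)[C@@H]1C=C(C)[C@H](COc2ccc3ccc(=O)oc3c2)[C@](C)(CCCO[Si](C)(C(C)C)C(C)C)C1 | intermediate
26 | 7-{[(1R,4S,6R)-6-(3-hydroxypropyl)-2,6-dimethyl-4-(prop-1-en-2-yl)cyclohex-2-en-1-yl]methoxy}-2H-chromen-2-one | C=C(C)[C@@H]1C=C(C)[C@H](COc2ccc3ccc(=O)oc3c2)[C@](C)(CCCO)C1 | intermediate
27 | 3-[(1R,2R,5S)-1,3-dimethyl-2-{[(2-oxo-2H-chromen-7-yl)oxy]methyl}-5-(prop-1-en-2-yl)cyclohex-3-en-1-yl]propanoic acid | C=C(C)[C@@H]1C=C(C)[C@H](COc2ccc3ccc(=O)oc3c2)[C@](C)(CCC(=O)O)C1 | target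

## Count and risks

Total step count: 14. Longest linear sequence: 13 (steps 1–5 and 7–14; step 6 is a one-step side branch).

Steps most likely to fail:

1. Step 5 (Proposed new method). Intermolecular silylation may outrun closure of the nine-membered ring, the amide base may attack the Si–Cl bond, or enolisation may occur at the γ-carbon and give the unstrained linear dienol ether. The fallback uses known chemistry and gives up the strap. It sets out from 8: kinetic enolisation with LDA at −78 °C and O-silylation with TBSCl/HMPA should give the acyclic cross-conjugated dienol ether tert-butyl{[(6R)-6-{3-[(tert-butyldimethylsilyl)oxy]propyl}-3,6-dimethylcyclohexa-1,3-dien-2-yl]oxy}dimethylsilane F1. Diels–Alder reaction with 15 under the conditions of step 7 should give the bis-TBS bicyclic adduct F2; only a modest intrinsic preference for attack anti to the longer arm is expected, so the unwanted diastereomer would have to be removed by chromatography. Buffered sodium amalgam then gives the desulfonylated diene F3, and a Sc(OTf)3-catalysed Mukaiyama aldol reaction with aqueous formaldehyde gives the hydroxymethyl ketone F4. Mesylation gives the mesylate F5, LiAlH4 reductive fragmentation the TBS-protected cyclohexenylmethanol F6, and Mitsunobu reaction with 24 the TBS-protected aryl ether F7. TBAF brings the sequence back at 26.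

2. Step 7. Bond formation at the diene terminus flanked by the quaternary carbon may be slow, which would open the way to open-chain Michael-type adducts by silyl transfer, to erosion of regiocontrol, or, if the temperature has to be raised, to Alder–Rickert extrusion of the saturated bridge with aromatisation. The fallback sets out from 12 and uses the more reactive cumulene (propa-1,2-dien-1-ylsulfonyl)benzene F8, obtained from phenyl prop-2-ynyl sulfone by Et3N isomerisation. It should add through its sulfonyl-activated double bond near room temperature with the same orientation to give the exo-methylene strapped adduct F9. Pd(PPh3)4/LiBHEt3 reductive desulfonylation of this allylic sulfone, with hydride delivered to the exocyclic terminus, comes back at 17.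

3. Step 11. The alkoxide may close onto the mesylate carbon to give an oxetane, hydride may cleave the S–O bond of the mesylate, or the ketone may simply be reduced without fragmentation. The fallback replaces steps 9–11 by an oxidative cleavage and sets out from 17: MeLi followed by 2-(phenylsulfonyl)-3-phenyloxaziridine should give the α-hydroxy ketone F10. Pb(OAc)4 in MeOH cleaves it to the keto ester methyl (1R,4S,6R)-4-acetyl-2,6-dimethyl-6-[3-({methyl[di(propan-2-yl)]silyl}oxy)propyl]cyclohex-2-ene-1-carboxylate F11. Non-basic methylenation with Cp2Ti(μ-Cl)(μ-CH2)AlMe2 gives the isopropenyl ester F12, and DIBAL reduction comes back at 23.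

Further compounds
F1 | step 5 | tert-butyl{[(6R)-6-{3-[(tert-butyldimethylsilyl)oxy]propyl}-3,6-dimethylcyclohexa-1,3-dien-2-yl]oxy}dimethylsilane | CC1=CC[C@@](C)(CCCO[Si](C)(C)C(C)(C)C)C=C1O[Si](C)(C)C(C)(C)C
F2 | step 5 | bis-TBS bicyclic adduct (analogue of 16 without strap) | CC=2[C@@H]1C(S(=O)(=O)c3ccc(C)cc3)=C(C)[C@H](C=2O[Si](C)(C)C(C)(C)C)[C@](C)(CCCO[Si](C)(C)C(C)(C)C)C1
F3 | step 5 | desulfonylated bis-TBS diene | CC=2[C@@H]1C=C(C)[C@H](C=2O[Si](C)(C)C(C)(C)C)[C@](C)(CCCO[Si](C)(C)C(C)(C)C)C1
F4 | step 5 | hydroxymethyl ketone with TBS-protected arm | CC2(CO)[C@@H]1C=C(C)[C@H](C2=O)[C@](C)(CCCO[Si](C)(C)C(C)(C)C)C1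
F5 | step 5 | mesylate of F4 | CC2(COS(C)(=O)=O)[C@@H]1C=C(C)[C@H](C2=O)[C@](C)(CCCO[Si](C)(C)C(C)(C)C)C1
F6 | step 5 | {(1R,4S,6R)-6-{3-[(tert-butyldimethylsilyl)oxy]propyl}-2,6-dimethyl-4-(prop-1-en-2-yl)cyclohex-2-en-1-yl}methanol | C=C(C)[C@@H]1C=C(C)[C@H](CO)[C@](C)(CCCO[Si](C)(C)C(C)(C)C)C1
F7 | step 5 | TBS-protected aryl ether (analogue of 25) | C=C(C)[C@@H]1C=C(C)[C@H](COc2ccc3ccc(=O)oc3c2)[C@](C)(CCCO[Si](C)(C)C(C)(C)C)C1
F8 | step 7 | (propa-1,2-dien-1-ylsulfonyl)benzene | C=C=CS(=O)(=O)c1ccccc1
F9 | step 7 | exo-methylene strapped adduct (allylic sulfone, sulfonyl-carbon epimers) | CC=2[C@@H]1C(S(=O)(=O)c3ccccc3)C(=C)[C@H](C=2O[Si]4(C(C)C)C(C)C)[C@](C)(CCCO4)C1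
F10 | step 11 | α-hydroxy ketone (tertiary carbinol epimers) | CC2(O)[C@@H]1C=C(C)[C@H](C2=O)[C@](C)(CCCO[Si](C)(C(C)C)C(C)C)C1
F11 | step 11 | methyl (1R,4S,6R)-4-acetyl-2,6-dimethyl-6-[3-({methyl[di(propan-2-yl)]silyl}oxy)propyl]cyclohex-2-ene-1-carboxylate | CC(=O)[C@@H]1C=C(C)[C@H](C(=O)OC)[C@](C)(CCCO[Si](C)(C(C)C)C(C)C)C1
F12 | step 11 | methyl (1R,4S,6R)-2,6-dimethyl-6-[3-({methyl[di(propan-2-yl)]silyl}oxy)propyl]-4-(prop-1-en-2-yl)cyclohex-2-ene-1-carboxylate | C=C(C)[C@@H]1C=C(C)[C@H](C(=O)OC)[C@](C)(CCCO[Si](C)(C(C)C)C(C)C)C1
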